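Numbering: decalin C1–C10 as in drimanes (Br on C3, gem-dimethyl on C4, ring fusion C5/C10, methylene on C8), C11 is the benzylic CH2 on C9, arene carbons Ar1–Ar6 (C11 on Ar1, OH on Ar3 and Ar6, CHO on Ar4).
Cuts: Ar2–Ar3, Ar1–Ar6 and Ar5–Ar6 (arene back to a C11-propargyl decalin, an alkenyl(methoxy)carbene chromium complex and one CO); then C11–C(alkyne); then C4–C5 and C9–C10 (both carbocycles from an open (6Z)-keto ester); then the bond between the acetoacetate γ-carbon and neryl C1.
Enabling feature: ring Ar1–Ar6 is a hydroquinone whose para oxygens (Ar3, Ar6) sit next to the formyl carbon (Ar4) and to C11 (Ar1), with Ar2 and Ar5 bare. This is the pattern in which a terminal alkyne (Ar1, Ar2), an alkenyl(methoxy)carbene (Ar3–Ar5) and CO (Ar6) assemble, and building this electron-rich ring last keeps it out of the bromonium chemistry that installs C3–Br.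
Forward order: the chain is joined (neryl bromide plus acetoacetate dianion), ring A and then ring B close in one bromonium cascade, C8 is methylenated, C11 becomes CH2–C≡CH, the arene closes by benzannulation, and desilylation, benzylic oxidation and O-demethylation finish.
Stereochemistry: C3, C5, C9 and C10 are set together in the cascade (Z alkene and anti addition through a chair give the cis fusion, equatorial Br and equatorial C9 ester). The absolute configuration comes from a (−)-menthyl ester whose two diastereomeric cyclisation products are separated, and no stereocentre is touched afterwards.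

Key step: step 10

Remark on the chemistry: the SMILES is read as the cis-fused decalin with the C3 bromine, the C5 hydrogen and the C9 hydrogen all on the face of the C10 methyl group (3S,5S,9R,10R in the numbering above). (−)-Menthyl acetoacetate and Et2SBr·SbCl5Br are assumed to be purchasable.

Step 1
Reactants: 1 nerol
Product: 2 neryl bromide, (2Z)-1-bromo-3,7-dimethylocta-2,6-diene
Conditions: PBr3 (0.4 equiv), Et2O, −10 °C
Reagents that add atoms: phosphorus tribromide, BrP(Br)Br
Why: Conversion of a primary allylic alcohol into the bromide with PBr3 at low temperature is an SN2-type substitution that should leave the Z geometry of the 2,3-alkene intact; the bromide is used crude.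

Step 2
Reactants: 3 (−)-menthyl acetoacetate; 2 neryl bromide
Product: 5 (1R,2S,5R)-menthyl (6Z)-7,11-dimethyl-3-oxododeca-6,10-dienoate, via acetoacetate dianion 4 (not isolated)
Conditions: NaH, THF, 0 °C; n-BuLi, 0 °C; 2, 0 °C to rt; 1 M HCl
Reagents that add atoms: none
Why: γ-Alkylation of an acetoacetate dianion: the more basic terminal carbanion attacks the allylic bromide in an SN2 reaction, which should join the chain without touching the alkene geometry or the menthyl ester.

Step 3
Reactants: 5 menthyl (6Z)-keto ester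
Product: 6 (1R,2S,5R)-menthyl (1S,4aS,6S,8aS)-6-bromo-5,5,8a-trimethyl-2-oxodecahydronaphthalene-1-carboxylate
Conditions: Et2SBr·SbCl5Br (1.1 equiv), MeNO2, −25 °C, 5 min; aq Na2SO3/NaHCO3; chromatography and crystallisation to remove the other diastereomer
Reagents that add atoms: bromodiethylsulfonium bromopentachloroantimonate, CC[S+](Br)CC.Cl[Sb-](Cl)(Cl)(Cl)(Cl)Br
Why: Bromonium-initiated cation–olefin bicyclisation terminated by a β-keto ester: Br+ goes to the terminal trisubstituted alkene, the (6Z)-alkene adds anti through a chair (Br equatorial on C3, cis to the C10 methyl, cis ring fusion dictated by the Z geometry) and the chelated Z enol closes ring B on the C10 cation with the ester equatorial at C9 (also the more stable epimer); the remote menthyl group is not expected to bias the face of bromonium formation, so the diastereomer with the antipodal decalin should form to a similar extent and is removed, the configuration of 6 being secured by X-ray diffraction using the anomalous scattering of bromine.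

Step 4
Reactants: 6 bromo keto ester
Product: 7 (1R,2S,5R)-menthyl (1R,4aS,6S,8aS)-6-bromo-5,5,8a-trimethyl-2-methylidenedecahydronaphthalene-1-carboxylate
Conditions: Ph3PCH3Br, KN(SiMe3)2, toluene/THF, 0 to 50 °C
Reagents that add atoms: methyltriphenylphosphonium bromide, C[P+](c1ccccc1)(c1ccccc1)c1ccccc1.[Br-]
Why: Wittig methylenation of the C8 ketone; the C9 hydrogen is shielded by the quaternary C10, so enolate formation should not outrun addition of the non-stabilised ylide (as in methylenations of related drimane keto esters), the C9 ester stays in its preferred equatorial position, and the equatorial C3 bromide has no anti-periplanar hydrogen for elimination.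

Step 5
Reactants: 7 methylene ester
Product: 8 [(1R,4aS,6S,8aS)-6-bromo-5,5,8a-trimethyl-2-methylidenedecahydronaphthalen-1-yl]methanol
Conditions: i-Bu2AlH (4 equiv), CH2Cl2, −78 to 0 °C; aq potassium sodium tartrate
Reagents that add atoms: none
Why: Hydride reduction of the ester to the primary alcohol, which releases menthol; the hindered secondary bromide and the 1,1-disubstituted alkene should not react with i-Bu2AlH at this temperature.

Step 6
Reactants: 8 primary alcohol
Product: 9 [(1R,4aS,6S,8aS)-6-bromo-5,5,8a-trimethyl-2-methylidenedecahydronaphthalen-1-yl]methyl trifluoromethanesulfonate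
Conditions: Tf2O, 2,6-lutidine, CH2Cl2, −78 °C
Reagents that add atoms: trifluoromethanesulfonic anhydride, O=S(=O)(OS(=O)(=O)C(F)(F)F)C(F)(F)F
Why: O-Sulfonylation of a primary alcohol; a triflate is chosen because C11 is β-branched and needs the best leaving group, and it is used at once because it is homoallylic.

Step 7
Reactants: 9 primary triflate
Product: 11 (1R,4aS,6S,8aR)-6-bromo-5,5,8a-trimethyl-2-methylidene-1-(prop-2-yn-1-yl)decahydronaphthalene, via trimethylsilyl alkyne 10 (not isolated)
Conditions: Me3SiC≡CH, n-BuLi, THF, −78 °C; 9, THF/DMPU, −78 to −20 °C; then K2CO3, MeOH, rt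
Reagents that add atoms: (trimethylsilyl)acetylene, C#C[Si](C)(C)C
Why: SN2 alkylation of a lithium acetylide by a primary triflate in a dipolar medium, followed by base-mediated C–Si cleavage in methanol; C9 is not involved and the neopentyl-type secondary bromide at C3 is inert to substitution under these conditions.

Step 8
Reactants: 12 2-bromoallyl alcohol
Product: 13 (2-bromoallyloxy)(tert-butyl)dimethylsilane
Conditions: TBSCl, imidazole, CH2Cl2, rt
Reagents that add atoms: tert-butyldimethylsilyl chloride, CC(C)(C)[Si](C)(C)Cl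
Why: Standard silylation of a primary alcohol, which masks the future formyl carbon at the alcohol oxidation level.

Step 9
Reactants: 13 silyl ether; 14 chromium hexacarbonyl
Product: 17 pentacarbonyl{methoxy[3-(tert-butyldimethylsilyloxy)prop-1-en-2-yl]carbene}chromium, via 2-lithioallyl silyl ether 15 (not isolated), via lithium acylchromate 16 (not isolated)
Conditions: t-BuLi (2 equiv), Et2O, −78 °C; Cr(CO)6, THF, −78 to −30 °C; evaporate; Me3OBF4, CH2Cl2, 0 °C
Reagents that add atoms: trimethyloxonium tetrafluoroborate, C[O+](C)C.F[B-](F)(F)F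
Why: Fischer carbene synthesis: Br/Li exchange gives the alkenyllithium, which is kept cold so that the silyl group does not migrate from oxygen to carbon, it adds to a CO ligand of Cr(CO)6, and O-methylation of the resulting acylchromate by the oxonium salt gives the alkenyl(methoxy)carbene complex.

Step 10
Reactants: 11 propargyl bromo decalin; 17 alkenyl(methoxy)carbene complex
Product: 19 2-{[(1R,4aS,6S,8aR)-6-bromo-5,5,8a-trimethyl-2-methylidenedecahydronaphthalen-1-yl]methyl}-5-[(tert-butyldimethylsilyloxy)methyl]-4-methoxyphenol, via tricarbonylchromium arene complex 18 (not isolated)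
Conditions: 17 (1.5 equiv), THF, 50 °C, Ar; then air, Et2O, light, rt
Reagents that add atoms: none
Why: Thermal loss of one CO from 17 frees a site on chromium; the terminal alkyne of 11 inserts into the Cr=C bond with its unsubstituted carbon bonding to the carbene carbon (Ar2–Ar3), a CO ligand inserts to give a chromium-bound dienylketene (Ar1–Ar6), and ring closure onto the alkenyl CH2 (Ar5–Ar6) followed by enolisation gives the phenol as its Cr(CO)3 complex 18, which air demetalates. The closest known reaction type is the Dötz benzannulation of alkenyl(alkoxy)carbene complexes of zerovalent chromium with terminal alkynes, which is well established. The single ring formed, the arene, closes by a 6π-electrocyclisation of the metal-templated triene that has the ketene as one terminus, and it aromatises by tautomerisation. No stereocentre is created, and C3, C5, C9 and C10 lie outside the reacting system. The step needs regioselective insertion (the C11-bearing alkyne carbon next to the CO-derived Ar6), which the steric preference of a terminal alkyne for keeping its substituent away from the carbene carbon secures. It also needs chemoselectivity, which rests on the inertness of the hindered secondary bromide and of the 1,1-disubstituted alkene towards the carbene complex at 50 °C, the alkene being only two carbons from the alkyne and thus too close for an intramolecular cyclopropanation; the two oxygens end up para and the silyloxymethyl group on Ar4 next to the methoxy group.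

Step 11
Reactants: 19 silyl ether
Product: 20 2-{[(1R,4aS,6S,8aR)-6-bromo-5,5,8a-trimethyl-2-methylidenedecahydronaphthalen-1-yl]methyl}-5-(hydroxymethyl)-4-methoxyphenol
Conditions: Bu4NF, THF, 0 °C; H2O
Reagents that add atoms: none
Why: Fluoride-mediated Si–O cleavage; the phenol is only deprotonated reversibly and the hindered secondary bromide should not react with fluoride at 0 °C.

Step 12
Reactants: 20 benzylic alcohol
Product: 21 4-{[(1R,4aS,6S,8aR)-6-bromo-5,5,8a-trimethyl-2-methylidenedecahydronaphthalen-1-yl]methyl}-5-hydroxy-2-methoxybenzaldehyde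
Conditions: MnO2 (activated, excess), CH2Cl2, rt
Reagents that add atoms: none
Why: Heterogeneous MnO2 oxidation of an electron-rich benzylic alcohol to the aldehyde, which should be much faster than oxidation of the para-methoxyphenol and does not proceed to the acid.

Step 13
Reactants: 21 methoxy aldehyde
Product: 22 4-{[(1R,4aS,6S,8aR)-6-bromo-5,5,8a-trimethyl-2-methylidenedecahydronaphthalen-1-yl]methyl}-2,5-dihydroxybenzaldehyde
Conditions: BCl3 (1 M in CH2Cl2), CH2Cl2, −78 °C; MeOH then aq NaHCO3 at −78 °C
Reagents that add atoms: none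
Why: Chelation-directed ether cleavage: BCl3 is held between the formyl oxygen and the ortho methoxy oxygen and chloride removes the methyl group, while the low temperature and the cold buffered quench are meant to keep the C8 methylene from being protonated and captured by the Ar6 hydroxyl.

Compound list
1 | nerol, (2Z)-3,7-dimethylocta-2,6-dien-1-ol | CC(C)=CCC/C(C)=C\CO | starting material
2 | neryl bromide, (2Z)-1-bromo-3,7-dimethylocta-2,6-diene | CC(C)=CCC/C(C)=C\CBr | intermediate
3 | (−)-menthyl acetoacetate, (1R,2S,5R)-5-methyl-2-(propan-2-yl)cyclohexyl 3-oxobutanoate | CC(C)[C@@H]1CC[C@@H](C)C[C@H]1OC(=O)CC(C)=O | starting material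
4 | sodium lithium dianion (1,3-dienolate) of 3 | CC(C)[C@@H]1CC[C@@H](C)C[C@H]1OC([O-])=CC([O-])=C.[Na+].[Li+] | intermediate
5 | (1R,2S,5R)-menthyl (6Z)-7,11-dimethyl-3-oxododeca-6,10-dienoate | CC(C)[C@@H]1CC[C@@H](C)C[C@H]1OC(=O)CC(=O)CC/C=C(C)\CCC=C(C)C | intermediate
6 | (1R,2S,5R)-menthyl (1S,4aS,6S,8aS)-6-bromo-5,5,8a-trimethyl-2-oxodecahydronaphthalene-1-carboxylate (cis-fused) | O=C1CC[C@@H]2C(C)(C)[C@@H](Br)CC[C@]2(C)[C@@H]1C(=O)O[C@@H]3C[C@H](C)CC[C@H]3C(C)C | intermediate
7 | (1R,2S,5R)-menthyl (1R,4aS,6S,8aS)-6-bromo-5,5,8a-trimethyl-2-methylidenedecahydronaphthalene-1-carboxylate | C=C1CC[C@@H]2C(C)(C)[C@@H](Br)CC[C@]2(C)[C@@H]1C(=O)O[C@@H]3C[C@H](C)CC[C@H]3C(C)C | intermediate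
8 | [(1R,4aS,6S,8aS)-6-bromo-5,5,8a-trimethyl-2-methylidenedecahydronaphthalen-1-yl]methanol | C=C1CC[C@@H]2C(C)(C)[C@@H](Br)CC[C@]2(C)[C@@H]1CO | intermediate
9 | [(1R,4aS,6S,8aS)-6-bromo-5,5,8a-trimethyl-2-methylidenedecahydronaphthalen-1-yl]methyl trifluoromethanesulfonate | C=C1CC[C@@H]2C(C)(C)[C@@H](Br)CC[C@]2(C)[C@@H]1COS(=O)(=O)C(F)(F)F | intermediate
10 | (1R,4aS,6S,8aR)-6-bromo-5,5,8a-trimethyl-2-methylidene-1-[3-(trimethylsilyl)prop-2-yn-1-yl]decahydronaphthalene | C=C1CC[C@@H]2C(C)(C)[C@@H](Br)CC[C@]2(C)[C@@H]1CC#C[Si](C)(C)C | intermediate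
11 | (1R,4aS,6S,8aR)-6-bromo-5,5,8a-trimethyl-2-methylidene-1-(prop-2-yn-1-yl)decahydronaphthalene | C=C1CC[C@@H]2C(C)(C)[C@@H](Br)CC[C@]2(C)[C@@H]1CC#C | intermediate
12 | 2-bromoallyl alcohol, 2-bromoprop-2-en-1-ol | C=C(Br)CO | starting material
13 | (2-bromoallyloxy)(tert-butyl)dimethylsilane | C=C(Br)CO[Si](C)(C)C(C)(C)C | intermediate
14 | chromium hexacarbonyl | O=C=[Cr](=C=O)(=C=O)(=C=O)(=C=O)=C=O | starting material
15 | [3-(tert-butyldimethylsilyloxy)prop-1-en-2-yl]lithium | [Li]C(=C)CO[Si](C)(C)C(C)(C)C | intermediate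
16 | lithium pentacarbonyl{2-[(tert-butyldimethylsilyloxy)methyl]acryloyl}chromate | [Li+].[O-]C(=[Cr](=C=O)(=C=O)(=C=O)(=C=O)=C=O)C(=C)CO[Si](C)(C)C(C)(C)C | intermediate
17 | pentacarbonyl{methoxy[3-(tert-butyldimethylsilyloxy)prop-1-en-2-yl]carbene}chromium | COC(=[Cr](=C=O)(=C=O)(=C=O)(=C=O)=C=O)C(=C)CO[Si](C)(C)C(C)(C)C | intermediate
18 | η6-tricarbonylchromium complex of 19 (chromium on the new arene ring; written as two fragments) | C=C1CC[C@@H]2C(C)(C)[C@@H](Br)CC[C@]2(C)[C@@H]1Cc1cc(OC)c(CO[Si](C)(C)C(C)(C)C)cc1O.O=C=[Cr](=C=O)=C=O | intermediate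
19 | 2-{[(1R,4aS,6S,8aR)-6-bromo-5,5,8a-trimethyl-2-methylidenedecahydronaphthalen-1-yl]methyl}-5-[(tert-butyldimethylsilyloxy)methyl]-4-methoxyphenol | C=C1CC[C@@H]2C(C)(C)[C@@H](Br)CC[C@]2(C)[C@@H]1Cc1cc(OC)c(CO[Si](C)(C)C(C)(C)C)cc1O | intermediate
20 | 2-{[(1R,4aS,6S,8aR)-6-bromo-5,5,8a-trimethyl-2-methylidenedecahydronaphthalen-1-yl]methyl}-5-(hydroxymethyl)-4-methoxyphenol | C=C1CC[C@@H]2C(C)(C)[C@@H](Br)CC[C@]2(C)[C@@H]1Cc1cc(OC)c(CO)cc1O | intermediate
21 | 4-{[(1R,4aS,6S,8aR)-6-bromo-5,5,8a-trimethyl-2-methylidenedecahydronaphthalen-1-yl]methyl}-5-hydroxy-2-methoxybenzaldehyde | C=C1CC[C@@H]2C(C)(C)[C@@H](Br)CC[C@]2(C)[C@@H]1Cc1cc(OC)c(C=O)cc1O | intermediate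
22 | 4-{[(1R,4aS,6S,8aR)-6-bromo-5,5,8a-trimethyl-2-methylidenedecahydronaphthalen-1-yl]methyl}-2,5-dihydroxybenzaldehyde | C=C1CC[C@@H]2C(C)(C)[C@@H](Br)CC[C@]2(C)[C@@H]1Cc1cc(O)c(C=O)cc1O | target

Total step count: 13. Longest linear sequence: 11 steps (steps 1–7 and 10–13, from nerol); the carbene complex (steps 8 and 9) joins at step 10.

Steps most likely to fail

Step 3. The two diastereomeric cyclisation products may co-elute and co-crystallise, so that the absolute configuration cannot be selected at this stage. Fallback: setting out from 6 in admixture with its diastereomer, steps 4 and 5 are run on the mixture. This should give 7 together with its diastereomer, (1R,2S,5R)-menthyl (1S,4aR,6R,8aR)-6-bromo-5,5,8a-trimethyl-2-methylidenedecahydronaphthalene-1-carboxylate F1. Reduction then removes menthol and leaves the racemic alcohol, that is 8 together with its enantiomer [(1S,4aR,6R,8aR)-6-bromo-5,5,8a-trimethyl-2-methylidenedecahydronaphthalen-1-yl]methanol F2. Acylation with (1S)-camphanic chloride (Et3N, DMAP, CH2Cl2) should give the (1S,4R)-camphanate of 8 F3 and the (1S,4R)-camphanate of the enantiomeric alcohol F4. These diastereomers have their stereocentres only a few bonds apart and are separated by crystallisation or HPLC, with X-ray assignment through bromine. Methanolysis of F3 (K2CO3, MeOH) returns the route to 8.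

Step 7. The basic acetylide may remove the allylic C9 hydrogen and eliminate triflate across C9–C11, or the homoallylic triflate may ionise, instead of undergoing substitution at the β-branched C11. Fallback: setting out from 8, oxidation with Dess–Martin periodinane (NaHCO3, CH2Cl2) should give (1R,4aS,6S,8aS)-6-bromo-5,5,8a-trimethyl-2-methylidenedecahydronaphthalene-1-carbaldehyde F5, used at once. Wittig reaction with Ph3P=CHOMe (from Ph3PCH2OMe chloride and KN(SiMe3)2, THF, −78 to 0 °C) gives the enol ether (1R,4aS,6S,8aS)-6-bromo-1-(2-methoxyethenyl)-5,5,8a-trimethyl-2-methylidenedecahydronaphthalene F6 as an E/Z mixture. Brief hydrolysis (dilute HCl, THF, 0 °C) gives the homologated aldehyde 2-[(1R,4aS,6S,8aR)-6-bromo-5,5,8a-trimethyl-2-methylidenedecahydronaphthalen-1-yl]acetaldehyde F7. Treatment of F7 with dimethyl (1-diazo-2-oxopropyl)phosphonate and K2CO3 in MeOH converts the formyl group into the terminal alkyne, and the route is rejoined at 11. The C11–C bond is thus made by olefination at an sp2 carbon and not by displacement at a hindered sp3 carbon.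

Step 13. HCl formed from BCl3 may protonate the C8 methylene, and the tertiary cation may be trapped by the Ar6 oxygen (closure to a chroman) or lose a proton into the ring. Fallback: setting out from 21, oxidative demethylation with (NH4)2Ce(NO3)6 in MeCN/H2O at 0 °C should give the quinone 4-{[(1R,4aS,6S,8aR)-6-bromo-5,5,8a-trimethyl-2-methylidenedecahydronaphthalen-1-yl]methyl}-3,6-dioxocyclohexa-1,4-diene-1-carbaldehyde F8. F8 is reduced without isolation by Na2S2O4 in THF/H2O to the hydroquinone, and the route is rejoined at 22 without any Lewis acid.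

Further compounds
F1 | step 3 | (1R,2S,5R)-menthyl (1S,4aR,6R,8aR)-6-bromo-5,5,8a-trimethyl-2-methylidenedecahydronaphthalene-1-carboxylate | C=C1CC[C@H]2C(C)(C)[C@H](Br)CC[C@@]2(C)[C@H]1C(=O)O[C@@H]3C[C@H](C)CC[C@H]3C(C)C
F2 | step 3 | [(1S,4aR,6R,8aR)-6-bromo-5,5,8a-trimethyl-2-methylidenedecahydronaphthalen-1-yl]methanol | C=C1CC[C@H]2C(C)(C)[C@H](Br)CC[C@@]2(C)[C@H]1CO
F3 | step 3 | [(1R,4aS,6S,8aS)-6-bromo-5,5,8a-trimethyl-2-methylidenedecahydronaphthalen-1-yl]methyl (1S,4R)-camphanate | C=C1CC[C@@H]2C(C)(C)[C@@H](Br)CC[C@]2(C)[C@@H]1COC(=O)[C@@]34CC[C@@](C)(C(=O)O3)C4(C)C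
F4 | step 3 | [(1S,4aR,6R,8aR)-6-bromo-5,5,8a-trimethyl-2-methylidenedecahydronaphthalen-1-yl]methyl (1S,4R)-camphanate | C=C1CC[C@H]2C(C)(C)[C@H](Br)CC[C@@]2(C)[C@H]1COC(=O)[C@@]34CC[C@@](C)(C(=O)O3)C4(C)C
F5 | step 7 | (1R,4aS,6S,8aS)-6-bromo-5,5,8a-trimethyl-2-methylidenedecahydronaphthalene-1-carbaldehyde | C=C1CC[C@@H]2C(C)(C)[C@@H](Br)CC[C@]2(C)[C@@H]1C=O
F6 | step 7 | (1R,4aS,6S,8aS)-6-bromo-1-(2-methoxyethenyl)-5,5,8a-trimethyl-2-methylidenedecahydronaphthalene (E/Z mixture) | C=C1CC[C@@H]2C(C)(C)[C@@H](Br)CC[C@]2(C)[C@@H]1C=COC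
F7 | step 7 | 2-[(1R,4aS,6S,8aR)-6-bromo-5,5,8a-trimethyl-2-methylidenedecahydronaphthalen-1-yl]acetaldehyde | C=C1CC[C@@H]2C(C)(C)[C@@H](Br)CC[C@]2(C)[C@@H]1CC=O
F8 | step 13 | 4-{[(1R,4aS,6S,8aR)-6-bromo-5,5,8a-trimethyl-2-methylidenedecahydronaphthalen-1-yl]methyl}-3,6-dioxocyclohexa-1,4-diene-1-carbaldehyde | C=C1CC[C@@H]2C(C)(C)[C@@H](Br)CC[C@]2(C)[C@@H]1CC3=CC(=O)C(C=O)=CC3=O
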